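**Plan**
1. Retrosynthesis: ring C is opened at O1–C2 (Mitsunobu closure) and the two halves are parted at C3–C4 (auxiliary-controlled enolate alkylation). Ring A gives up its C8–prenyl bond and the bond to the future C4 to two directed lithiations of resorcinol bis-MOM ether.
2. On ring B the pyran (ring D) is cut at C3'–CH= and at O–CMe2, which leads back to 2,4-dihydroxybenzaldehyde and 3-methylbut-2-enal.
3. Enabling feature: ring B is a resorcinol whose C3' lies between the oxygens on C2' and C4'. While C1' carries a formyl group (the carbon that later becomes C3 of ring C), the carbonyl holds the 2'-OH in a hydrogen bond, so the enal condenses at C3' and the oxatriene closes on the 4'-oxygen only.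
4. Forward order: ring D on ring B (step 1); O-allylation, one-carbon homologation and N-acylation (steps 2–6); ring A bromide (steps 7–11); union at C3–C4 (step 12); reduction, MOM removal, closure of ring C and deallylation (steps 13–16).
5. Stereochemistry: the only stereocentre, C3 (R), comes from alkylation of the sodium Z-enolate of the (4R)-4-benzyloxazolidinone imide on the face away from the benzyl group; no later step touches it.
6. Helpers: the formyl group (kept, it becomes C3), the allyl ether on O2' (blocks closure of a five-membered ring, removed last), and the MOM ethers on ring A (direct both lithiations, removed before ring closure).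

Key step: step 1

Remark on the chemistry: the SMILES is read as the (3R)-isoflavan; isoflavan locants are used for the target (rings A and C = chroman, ring B = the 3-aryl group with primed locants, ring D = the dimethylpyran on ring B).

**Step 1**
Reactants: 1 2,4-dihydroxybenzaldehyde; 2 3-methylbut-2-enal
Product: 4 5-hydroxy-2,2-dimethyl-2H-chromene-6-carbaldehyde, via ortho-quinone methide 3 (not isolated)
Conditions: ethylenediammonium diacetate (0.2 equiv), xylene, reflux
Reagents that add atoms: 3-methylbut-2-enal (compound 2), CC(C)=CC=O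
Why: Ethylenediammonium diacetate turns 2 into an iminium ion that is attacked by C3 of 1 (Knoevenagel-type C-alkylation ortho to the 4-hydroxyl), and loss of the amine gives ortho-quinone methide 3, a 1-oxatriene that cyclises to form the O–CMe2 bond. The closest known reaction type is the amine-mediated formal [3+3] chromene annulation of 2,4-dihydroxyaryl aldehydes and ketones with enals. The pyran ring closes by a thermal disrotatory oxa-6π electrocyclisation, a pericyclic closure and not a polar exo or endo attack. No stereocentre is created, because the new sp3 carbon carries two methyl groups. The step needs regioselectivity in two senses, C–C bond formation at C3 and not C5 and O–C bond formation through the 4-hydroxyl and not the 2-hydroxyl; the hydrogen bond between the 2-hydroxyl and the formyl oxygen keeps that hydroxyl out of the condensation and makes C3, the carbon between the two oxygens, the enol-like nucleophilic position.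

**Step 2**
Reactants: 4 5-hydroxy-2,2-dimethyl-2H-chromene-6-carbaldehyde; 5 3-bromoprop-1-ene (allyl bromide)
Product: 6 2,2-dimethyl-5-(prop-2-en-1-yloxy)-2H-chromene-6-carbaldehyde
Conditions: K2CO3, DMF, 60 °C
Reagents that add atoms: allyl bromide (compound 5), C=CCBr
Why: Williamson etherification of the only phenol: carbonate in warm DMF deprotonates the hydrogen-bonded 5-hydroxyl and the phenoxide is O-alkylated by the allylic bromide in an SN2 reaction, while the aldehyde and the chromene are inert.

**Step 3**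
Reactants: 6 2,2-dimethyl-5-(prop-2-en-1-yloxy)-2H-chromene-6-carbaldehyde; 7 (methoxymethyl)triphenylphosphonium chloride
Product: 8 6-(2-methoxyethenyl)-2,2-dimethyl-5-(prop-2-en-1-yloxy)-2H-chromene (E/Z mixture)
Conditions: KOt-Bu, THF, 0 °C to rt
Reagents that add atoms: (methoxymethyl)triphenylphosphonium chloride (compound 7), COC[P+](c1ccccc1)(c1ccccc1)c1ccccc1.[Cl-]
Why: Wittig olefination with the non-stabilised methoxymethylene ylide converts the aldehyde into the enol ether as an E/Z mixture whose isomers converge in the next step, and neither the allyl ether nor the chromene reacts with the ylide.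

**Step 4**
Reactants: 8 6-(2-methoxyethenyl)-2,2-dimethyl-5-(prop-2-en-1-yloxy)-2H-chromene
Product: 9 [2,2-dimethyl-5-(prop-2-en-1-yloxy)-2H-chromen-6-yl]acetaldehyde
Conditions: aq HCl (2 mol/L), THF, 40 °C
Reagents that add atoms: water, O
Why: Acid-catalysed enol ether hydrolysis (protonation at carbon, hydration of the oxocarbenium ion, loss of methanol) unmasks the homologated aldehyde under conditions that aryl allyl ethers and 2,2-dimethylchromenes tolerate; the crude aldehyde should be used at once because arylacetaldehydes self-condense.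

**Step 5**
Reactants: 9 [2,2-dimethyl-5-(prop-2-en-1-yloxy)-2H-chromen-6-yl]acetaldehyde
Product: 10 [2,2-dimethyl-5-(prop-2-en-1-yloxy)-2H-chromen-6-yl]acetic acid
Conditions: NaClO2, NaH2PO4, 2-methylbut-2-ene, t-BuOH/H2O, 0 °C to rt
Reagents that add atoms: sodium chlorite, [Na+].[O-]Cl=O
Why: Pinnick oxidation converts the aldehyde into the acid through its chlorite adduct without touching the alkenes, because 2-methylbut-2-ene scavenges the hypochlorous acid that would otherwise chlorinate the electron-rich ring and double bonds.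

**Step 6**
Reactants: 10 [2,2-dimethyl-5-(prop-2-en-1-yloxy)-2H-chromen-6-yl]acetic acid; 11 (4R)-4-benzyl-1,3-oxazolidin-2-one
Product: 13 (4R)-4-benzyl-3-{[2,2-dimethyl-5-(prop-2-en-1-yloxy)-2H-chromen-6-yl]acetyl}-1,3-oxazolidin-2-one, via mixed pivalic anhydride 12 (not isolated)
Conditions: t-BuCOCl, Et3N, THF, −20 °C; then 11, LiCl, rt
Reagents that add atoms: (4R)-4-benzyl-1,3-oxazolidin-2-one (compound 11), O=C1OC[C@@H](Cc2ccccc2)N1
Why: N-Acylation of the oxazolidinone through the mixed pivalic anhydride (LiCl/Et3N procedure), in which the auxiliary nitrogen attacks the unhindered arylacetyl carbonyl and not the tert-butyl-shielded one; no stereocentre is formed or disturbed.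

**Step 7**
Reactants: 14 benzene-1,3-diol (resorcinol); 15 chloromethyl methyl ether
Product: 16 1,3-bis(methoxymethoxy)benzene
Conditions: i-Pr2NEt, CH2Cl2, 0 °C to rt
Reagents that add atoms: chloromethyl methyl ether (compound 15), COCCl
Why: Twofold Williamson-type O-alkylation of the phenols with the reactive α-chloro ether installs the MOM groups, which later direct both lithiations.

**Step 8**
Reactants: 16 1,3-bis(methoxymethoxy)benzene; 17 1-bromo-3-methylbut-2-ene (prenyl bromide)
Product: 19 1,3-bis(methoxymethoxy)-2-(3-methylbut-2-en-1-yl)benzene, via aryllithium 18 (not isolated)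
Conditions: n-BuLi, THF, 0 °C; then CuBr·SMe2 (0.1 equiv), 17, −78 °C to rt
Reagents that add atoms: prenyl bromide (compound 17), CC(C)=CCBr
Why: Directed ortho-metalation takes place at C2 because this position is flanked by both MOM ethers, and the aryllithium is then allylated at the primary carbon of prenyl bromide under copper catalysis (SN2 in preference to SN2′).

**Step 9**
Reactants: 19 1,3-bis(methoxymethoxy)-2-(3-methylbut-2-en-1-yl)benzene; 20 N,N-dimethylformamide
Product: 22 2,4-bis(methoxymethoxy)-3-(3-methylbut-2-en-1-yl)benzaldehyde, via aryllithium 21 (not isolated)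
Conditions: n-BuLi, TMEDA, THF, −20 to 0 °C; then DMF; H2O
Reagents that add atoms: N,N-dimethylformamide (compound 20), CN(C)C=O
Why: A second directed ortho-metalation occurs next to a MOM ether (the two open ortho positions are equivalent by symmetry) and the aryllithium is formylated by DMF (Bouveault-type aldehyde synthesis).

**Step 10**
Reactants: 22 2,4-bis(methoxymethoxy)-3-(3-methylbut-2-en-1-yl)benzaldehyde
Product: 23 [2,4-bis(methoxymethoxy)-3-(3-methylbut-2-en-1-yl)phenyl]methanol
Conditions: NaBH4, MeOH, 0 °C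
Reagents that add atoms: none
Why: Hydride reduction of the aldehyde with NaBH4 gives the benzylic alcohol, the acetals and the trisubstituted alkene being inert to borohydride.

**Step 11**
Reactants: 23 [2,4-bis(methoxymethoxy)-3-(3-methylbut-2-en-1-yl)phenyl]methanol
Product: 25 1-(bromomethyl)-2,4-bis(methoxymethoxy)-3-(3-methylbut-2-en-1-yl)benzene, via mesylate 24 (not isolated)
Conditions: MeSO2Cl, Et3N, THF, 0 °C; then LiBr, rt
Reagents that add atoms: lithium bromide, [Li+].[Br-]
Why: Mesylation followed by in situ displacement with bromide (Finkelstein-type SN2) gives the benzylic bromide under non-acidic conditions that spare the MOM acetals; the electron-rich bromide should be used directly.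

**Step 12**
Reactants: 13 (4R)-4-benzyl-3-{[2,2-dimethyl-5-(prop-2-en-1-yloxy)-2H-chromen-6-yl]acetyl}-1,3-oxazolidin-2-one; 25 1-(bromomethyl)-2,4-bis(methoxymethoxy)-3-(3-methylbut-2-en-1-yl)benzene
Product: 27 (4R)-4-benzyl-3-{(2R)-3-[2,4-bis(methoxymethoxy)-3-(3-methylbut-2-en-1-yl)phenyl]-2-[2,2-dimethyl-5-(prop-2-en-1-yloxy)-2H-chromen-6-yl]propanoyl}-1,3-oxazolidin-2-one, via sodium enolate 26 (not isolated)
Conditions: NaN(SiMe3)2, THF, −78 °C; then 25, −78 to −40 °C
Reagents that add atoms: none
Why: Evans asymmetric alkylation, in which the chelated sodium Z-enolate is attacked by the benzylic bromide on the face opposite the C4 benzyl group of the (4R)-auxiliary; this sets the new centre as R (the future C3), the sense being that of the classical propionimide alkylations with the aryl group in place of methyl, and the minor diastereomer should be removable by chromatography.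

**Step 13**
Reactants: 27 the alkylated imide from step 12
Product: 28 (2R)-3-[2,4-bis(methoxymethoxy)-3-(3-methylbut-2-en-1-yl)phenyl]-2-[2,2-dimethyl-5-(prop-2-en-1-yloxy)-2H-chromen-6-yl]propan-1-ol
Conditions: LiBH4, MeOH (1 equiv), THF, 0 °C
Reagents that add atoms: none
Why: Reductive removal of the auxiliary with LiBH4 (hydride attack at the more electrophilic exocyclic imide carbonyl) gives the primary alcohol at low temperature without enolisation of the α-aryl centre, and the auxiliary is recovered.

**Step 14**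
Reactants: 28 (2R)-3-[2,4-bis(methoxymethoxy)-3-(3-methylbut-2-en-1-yl)phenyl]-2-[2,2-dimethyl-5-(prop-2-en-1-yloxy)-2H-chromen-6-yl]propan-1-ol
Product: 29 4-{(2R)-2-[2,2-dimethyl-5-(prop-2-en-1-yloxy)-2H-chromen-6-yl]-3-hydroxypropyl}-2-(3-methylbut-2-en-1-yl)benzene-1,3-diol
Conditions: HCl (3 mol/L), MeOH, 40 °C
Reagents that add atoms: none
Why: Acid-catalysed methanolysis cleaves the two aryl MOM acetals through the oxocarbenium pathway faster than acid adds to the prenyl or chromene double bonds at this temperature, while the allyl ether on ring B is stable, so only the ring A hydroxyls are freed.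

**Step 15**
Reactants: 29 4-{(2R)-2-[2,2-dimethyl-5-(prop-2-en-1-yloxy)-2H-chromen-6-yl]-3-hydroxypropyl}-2-(3-methylbut-2-en-1-yl)benzene-1,3-diol
Product: 30 (3R)-3-[2,2-dimethyl-5-(prop-2-en-1-yloxy)-2H-chromen-6-yl]-8-(3-methylbut-2-en-1-yl)-3,4-dihydro-2H-chromen-7-ol
Conditions: PPh3, DIAD, THF (0.02 mol/L), 0 °C to rt
Reagents that add atoms: none
Why: Intramolecular Mitsunobu etherification, in which the activated primary alcohol is displaced by the ring A hydroxyl ortho to the side chain in a 6-exo-tet closure (the other ring A hydroxyl cannot reach and the ring B oxygen is blocked as its allyl ether), and the stereocentre, which is not the reacting carbon, is untouched.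

**Step 16**
Reactants: 30 (3R)-3-[2,2-dimethyl-5-(prop-2-en-1-yloxy)-2H-chromen-6-yl]-8-(3-methylbut-2-en-1-yl)-3,4-dihydro-2H-chromen-7-ol
Product: 31 (3R)-3-(5-hydroxy-2,2-dimethyl-2H-chromen-6-yl)-8-(3-methylbut-2-en-1-yl)-3,4-dihydro-2H-chromen-7-ol
Conditions: Pd(PPh3)4 (5 mol %), morpholine, THF, rt
Reagents that add atoms: none
Why: Tsuji–Trost deallylation, in which zerovalent palladium ionises the aryl allyl ether to a π-allyl complex that is captured by morpholine, releasing the phenol under neutral conditions that leave the prenyl group, the chromene and the stereocentre unchanged.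

**Compound list**
1 | 2,4-dihydroxybenzaldehyde | O=Cc1ccc(O)cc1O | starting material
2 | 3-methylbut-2-enal | CC(C)=CC=O | starting material
3 | (3Z)-2-hydroxy-3-(3-methylbut-2-en-1-ylidene)-4-oxocyclohexa-1,5-diene-1-carbaldehyde (ortho-quinone methide, not isolated) | O=CC1=C(O)/C(=C/C=C(C)C)C(=O)C=C1 | intermediate
4 | 5-hydroxy-2,2-dimethyl-2H-chromene-6-carbaldehyde | CC1(C)C=Cc2c(O1)ccc(C=O)c2O | intermediate
5 | 3-bromoprop-1-ene (allyl bromide) | C=CCBr | starting material
6 | 2,2-dimethyl-5-(prop-2-en-1-yloxy)-2H-chromene-6-carbaldehyde | C=CCOc1c(C=O)ccc2OC(C)(C)C=Cc12 | intermediate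
7 | (methoxymethyl)triphenylphosphonium chloride | COC[P+](c1ccccc1)(c1ccccc1)c1ccccc1.[Cl-] | starting material
8 | 6-(2-methoxyethenyl)-2,2-dimethyl-5-(prop-2-en-1-yloxy)-2H-chromene (E/Z mixture) | COC=Cc1ccc2OC(C)(C)C=Cc2c1OCC=C | intermediate
9 | [2,2-dimethyl-5-(prop-2-en-1-yloxy)-2H-chromen-6-yl]acetaldehyde | O=CCc1ccc2OC(C)(C)C=Cc2c1OCC=C | intermediate
10 | [2,2-dimethyl-5-(prop-2-en-1-yloxy)-2H-chromen-6-yl]acetic acid | OC(=O)Cc1ccc2OC(C)(C)C=Cc2c1OCC=C | intermediate
11 | (4R)-4-benzyl-1,3-oxazolidin-2-one | O=C1OC[C@@H](Cc2ccccc2)N1 | starting material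
12 | [2,2-dimethyl-5-(prop-2-en-1-yloxy)-2H-chromen-6-yl]acetic pivalic anhydride (not isolated) | CC(C)(C)C(=O)OC(=O)Cc1ccc2OC(C)(C)C=Cc2c1OCC=C | intermediate
13 | (4R)-4-benzyl-3-{[2,2-dimethyl-5-(prop-2-en-1-yloxy)-2H-chromen-6-yl]acetyl}-1,3-oxazolidin-2-one | O=C1OC[C@@H](Cc2ccccc2)N1C(=O)Cc1ccc2OC(C)(C)C=Cc2c1OCC=C | intermediate
14 | benzene-1,3-diol (resorcinol) | Oc1cccc(O)c1 | starting material
15 | chloromethyl methyl ether | COCCl | starting material
16 | 1,3-bis(methoxymethoxy)benzene | COCOc1cccc(OCOC)c1 | intermediate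
17 | 1-bromo-3-methylbut-2-ene (prenyl bromide) | CC(C)=CCBr | starting material
18 | [2,6-bis(methoxymethoxy)phenyl]lithium (not isolated) | [Li]c1c(OCOC)cccc1OCOC | intermediate
19 | 1,3-bis(methoxymethoxy)-2-(3-methylbut-2-en-1-yl)benzene | COCOc1cccc(OCOC)c1CC=C(C)C | intermediate
20 | N,N-dimethylformamide | CN(C)C=O | starting material
21 | [2,4-bis(methoxymethoxy)-3-(3-methylbut-2-en-1-yl)phenyl]lithium (not isolated) | [Li]c1ccc(OCOC)c(CC=C(C)C)c1OCOC | intermediate
22 | 2,4-bis(methoxymethoxy)-3-(3-methylbut-2-en-1-yl)benzaldehyde | O=Cc1ccc(OCOC)c(CC=C(C)C)c1OCOC | intermediate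
23 | [2,4-bis(methoxymethoxy)-3-(3-methylbut-2-en-1-yl)phenyl]methanol | OCc1ccc(OCOC)c(CC=C(C)C)c1OCOC | intermediate
24 | [2,4-bis(methoxymethoxy)-3-(3-methylbut-2-en-1-yl)phenyl]methyl methanesulfonate (not isolated) | CS(=O)(=O)OCc1ccc(OCOC)c(CC=C(C)C)c1OCOC | intermediate
25 | 1-(bromomethyl)-2,4-bis(methoxymethoxy)-3-(3-methylbut-2-en-1-yl)benzene | BrCc1ccc(OCOC)c(CC=C(C)C)c1OCOC | intermediate
26 | sodium (Z)-enolate of imide 13 (not isolated) | [Na+].[O-]/C(=C\c1ccc2OC(C)(C)C=Cc2c1OCC=C)N1[C@H](Cc2ccccc2)COC1=O | intermediate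
27 | (4R)-4-benzyl-3-{(2R)-3-[2,4-bis(methoxymethoxy)-3-(3-methylbut-2-en-1-yl)phenyl]-2-[2,2-dimethyl-5-(prop-2-en-1-yloxy)-2H-chromen-6-yl]propanoyl}-1,3-oxazolidin-2-one | O=C1OC[C@@H](Cc2ccccc2)N1C(=O)[C@H](Cc1ccc(OCOC)c(CC=C(C)C)c1OCOC)c1ccc2OC(C)(C)C=Cc2c1OCC=C | intermediate
28 | (2R)-3-[2,4-bis(methoxymethoxy)-3-(3-methylbut-2-en-1-yl)phenyl]-2-[2,2-dimethyl-5-(prop-2-en-1-yloxy)-2H-chromen-6-yl]propan-1-ol | OC[C@H](Cc1ccc(OCOC)c(CC=C(C)C)c1OCOC)c1ccc2OC(C)(C)C=Cc2c1OCC=C | intermediate
29 | 4-{(2R)-2-[2,2-dimethyl-5-(prop-2-en-1-yloxy)-2H-chromen-6-yl]-3-hydroxypropyl}-2-(3-methylbut-2-en-1-yl)benzene-1,3-diol | OC[C@H](Cc1ccc(O)c(CC=C(C)C)c1O)c1ccc2OC(C)(C)C=Cc2c1OCC=C | intermediate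
30 | (3R)-3-[2,2-dimethyl-5-(prop-2-en-1-yloxy)-2H-chromen-6-yl]-8-(3-methylbut-2-en-1-yl)-3,4-dihydro-2H-chromen-7-ol | CC(C)=CCc1c(O)ccc2c1OC[C@@H](c1ccc3c(c1OCC=C)C=CC(C)(C)O3)C2 | intermediate
31 | (3R)-3-(5-hydroxy-2,2-dimethyl-2H-chromen-6-yl)-8-(3-methylbut-2-en-1-yl)-3,4-dihydro-2H-chromen-7-ol | CC(C)=CCc1c(O)ccc2c1OC[C@@H](c1ccc3c(c1O)C=CC(C)(C)O3)C2 | target

**Totals**
Total step count: 16. Longest linear sequence: 11 steps (steps 1 to 6, then steps 12 to 16).

**Steps most likely to fail**

Step 12. The imide enolate may collapse by loss of the oxazolidinone (ketene formation) when warmed. The acidic α-aryl centre of the product may be epimerised by base that is still present. The electron-rich bromide may ionise before it is captured.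
The fallback sets out from acid 10 and bromide 25 and avoids the imide. Acid 10 would be treated with n-BuLi and the dilithium amide of a C2-symmetric Koga-type tetramine, N,N′-bis[1-phenyl-2-(piperidin-1-yl)ethyl]propane-1,3-diamine, in THF at −78 °C. This should give the dilithium enediolate of acid 10 F1, which is alkylated within its chiral mixed aggregate by 25 to give (2R)-3-[2,4-bis(methoxymethoxy)-3-(3-methylbut-2-en-1-yl)phenyl]-2-[2,2-dimethyl-5-(prop-2-en-1-yloxy)-2H-chromen-6-yl]propanoic acid F2. This is a direct enantioselective enediolate alkylation; the enantiomer of the tetramine that delivers the R acid is to be fixed in a trial run, and the product carboxylate resists epimerisation. LiAlH4 in THF at 0 °C should then reduce F2 to alcohol 28, where the route is rejoined; compounds 13, 26 and 27 are bypassed.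

Step 14. Once the electron-rich, carbonyl-free ring A diol is exposed to acid, addition of the freed hydroxyls to the prenyl double bond (closure to a dimethyldihydropyran) and addition of methanol to the chromene double bond may compete with acetal cleavage.
The fallback sets out from aldehyde 22, moves the acid step to this stage, and carries ring A as silyl ethers. At this stage the formyl group lowers the nucleophilicity of both hydroxyls: one is hydrogen-bonded to it and the other is para to it. HCl in MeOH should give 2,4-dihydroxy-3-(3-methylbut-2-en-1-yl)benzaldehyde F3. Silylation with t-BuMe2SiOSO2CF3 and 2,6-lutidine in CH2Cl2 should give 2,4-bis[(tert-butyldimethylsilyl)oxy]-3-(3-methylbut-2-en-1-yl)benzaldehyde F4. Reduction with i-Bu2AlH at −78 °C (cold quench to suppress silyl migration) should give {2,4-bis[(tert-butyldimethylsilyl)oxy]-3-(3-methylbut-2-en-1-yl)phenyl}methanol F5. CBr4 and PPh3 should give 1-(bromomethyl)-2,4-bis[(tert-butyldimethylsilyl)oxy]-3-(3-methylbut-2-en-1-yl)benzene F6. Alkylation of enolate 26 with F6 as in step 12 should give (4R)-4-benzyl-3-{(2R)-3-{2,4-bis[(tert-butyldimethylsilyl)oxy]-3-(3-methylbut-2-en-1-yl)phenyl}-2-[2,2-dimethyl-5-(prop-2-en-1-yloxy)-2H-chromen-6-yl]propanoyl}-1,3-oxazolidin-2-one F7. LiBH4 should give (2R)-3-{2,4-bis[(tert-butyldimethylsilyl)oxy]-3-(3-methylbut-2-en-1-yl)phenyl}-2-[2,2-dimethyl-5-(prop-2-en-1-yloxy)-2H-chromen-6-yl]propan-1-ol F8. Bu4NF buffered with AcOH in THF at 0 °C should then remove both silyl groups without acid and give 29, where the route is rejoined.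

Step 9. Deprotonation at the benzylic and allylic CH2 of the prenyl chain, which is flanked by both MOM ethers, may compete with ring lithiation and lead to isomerisation of the double bond.
The fallback sets out from 1 and introduces the formyl group first and the prenyl group last. Compound 1 with 15 and i-Pr2NEt should give 2,4-bis(methoxymethoxy)benzaldehyde F9. Lithium 4-methylpiperazin-1-ide in THF at −20 °C adds to the aldehyde to give lithium [2,4-bis(methoxymethoxy)phenyl](4-methylpiperazin-1-yl)methanolate F10, which protects the formyl group in the flask. n-BuLi should then lithiate the position between the two MOM ethers to give the 3-lithio derivative of that amino alkoxide F11 (α-amino alkoxide directed ortho-metalation). Transmetalation with CuBr·SMe2, alkylation with 17 and aqueous work-up should release 22, where the route is rejoined; compounds 16, 18, 19 and 21 are bypassed.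

**Further compounds**
F1 | step 12 | dilithium enediolate of acid 10 | [Li]OC(O[Li])=Cc1ccc2OC(C)(C)C=Cc2c1OCC=C
F2 | step 12 | (2R)-3-[2,4-bis(methoxymethoxy)-3-(3-methylbut-2-en-1-yl)phenyl]-2-[2,2-dimethyl-5-(prop-2-en-1-yloxy)-2H-chromen-6-yl]propanoic acid | OC(=O)[C@H](Cc1ccc(OCOC)c(CC=C(C)C)c1OCOC)c1ccc2OC(C)(C)C=Cc2c1OCC=C
F3 | step 14 | 2,4-dihydroxy-3-(3-methylbut-2-en-1-yl)benzaldehyde | O=Cc1ccc(O)c(CC=C(C)C)c1O
F4 | step 14 | 2,4-bis[(tert-butyldimethylsilyl)oxy]-3-(3-methylbut-2-en-1-yl)benzaldehyde | O=Cc1ccc(O[Si](C)(C)C(C)(C)C)c(CC=C(C)C)c1O[Si](C)(C)C(C)(C)C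
F5 | step 14 | {2,4-bis[(tert-butyldimethylsilyl)oxy]-3-(3-methylbut-2-en-1-yl)phenyl}methanol | OCc1ccc(O[Si](C)(C)C(C)(C)C)c(CC=C(C)C)c1O[Si](C)(C)C(C)(C)C
F6 | step 14 | 1-(bromomethyl)-2,4-bis[(tert-butyldimethylsilyl)oxy]-3-(3-methylbut-2-en-1-yl)benzene | BrCc1ccc(O[Si](C)(C)C(C)(C)C)c(CC=C(C)C)c1O[Si](C)(C)C(C)(C)C
F7 | step 14 | (4R)-4-benzyl-3-{(2R)-3-{2,4-bis[(tert-butyldimethylsilyl)oxy]-3-(3-methylbut-2-en-1-yl)phenyl}-2-[2,2-dimethyl-5-(prop-2-en-1-yloxy)-2H-chromen-6-yl]propanoyl}-1,3-oxazolidin-2-one | O=C1OC[C@@H](Cc2ccccc2)N1C(=O)[C@H](Cc1ccc(O[Si](C)(C)C(C)(C)C)c(CC=C(C)C)c1O[Si](C)(C)C(C)(C)C)c1ccc2OC(C)(C)C=Cc2c1OCC=C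
F8 | step 14 | (2R)-3-{2,4-bis[(tert-butyldimethylsilyl)oxy]-3-(3-methylbut-2-en-1-yl)phenyl}-2-[2,2-dimethyl-5-(prop-2-en-1-yloxy)-2H-chromen-6-yl]propan-1-ol | OC[C@H](Cc1ccc(O[Si](C)(C)C(C)(C)C)c(CC=C(C)C)c1O[Si](C)(C)C(C)(C)C)c1ccc2OC(C)(C)C=Cc2c1OCC=C
F9 | step 9 | 2,4-bis(methoxymethoxy)benzaldehyde | O=Cc1ccc(OCOC)cc1OCOC
F10 | step 9 | lithium [2,4-bis(methoxymethoxy)phenyl](4-methylpiperazin-1-yl)methanolate | [Li]OC(N1CCN(C)CC1)c1ccc(OCOC)cc1OCOC
F11 | step 9 | 3-lithio derivative of lithium [2,4-bis(methoxymethoxy)phenyl](4-methylpiperazin-1-yl)methanolate | [Li]OC(N1CCN(C)CC1)c1ccc(OCOC)c([Li])c1OCOC
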